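The working ratio w falls from 3.47 early in the gamma run to 1.72 between the 50.0 s and 80.0 s readings of the beta run, and to 1.28 between its last two. Here w is the points of Z gained per point of E lost between two readings, multiplied by mean E over mean X. Time drops out, leaving the pull of D on X measured against the first-order loss of E.

| flask | E | D | remark | time |
|---|---|---|---|---|
| gamma | 0.050 M | 1.2 mM | the very flask that is asked about, followed so far |  |
| beta | 0.075 M | 1.2 mM | run made earlier |  |
| flask | 0.050 M | 1.2 mM |  | 2.0 min |

| run | time / s | Z / % | X / % | E / % |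
|---|---|---|---|---|
| gamma | 10.0 | 6.9 | 14.4 | 78.4 |
| gamma | 12.0 | 9.7 | 15.1 | 74.9 |
| gamma | 15.0 | 13.2 | 16.5 | 69.7 |
| beta | 25.0 | 26.1 | 18.2 | 54.8 |
| beta | 50.0 | 50.9 | 18.7 | 30.3 |
| beta | 80.0 | 71.0 | 14.7 | 14.6 |
| beta | 90.0 | 74.4 | 13.1 | 12.2 |
| beta | 120 | 85.1 | 8.9 | 5.5 |

(standard deviation of a reading: 0.3 percentage points)

- how much Z the flask holds at 2.0 min, in percent of the E charged
- how much X the flask holds at 2.0 min, in percent of the E charged
- how much E the flask holds at 2.0 min, in percent of the E charged

E is the easy part. Gamma at 15.0 s gives 0.0241 s⁻¹ and beta at 120 s gives 0.0242 s⁻¹, about the same constant. So the flask, which is the gamma run continued, should hold beta's 5.5% of E at 2.0 min.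

X is where two chemists part. The first says D fades with the clock, so percent curves ignore the charge and the flask simply repeats beta's last reading: X 8.9%, Z 85.1%.

The second says Z ties D up as G, so w follows cZ. Beta's last w belongs to a mean cZ of 59.8 mM, but the flask ends nearer the 45.7 mM of beta's earlier window. I side with the second. At equal E and equal Z gain per E lost, X goes inversely with w, which gives X 6.64% and, by balance, Z 87.9%, or cZ 43.9 mM.

The forecast gives Z 88.3%, X 6.1% and E 5.6%, holding that “gamma keeps more active catalyst”. The flask gives Z 87.8%, X 6.62%, E 5.61%.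

    D + X → D + Z (k = 70.0 M⁻¹ s⁻¹)
    D + Z ⇌ G (K = 30.0 M⁻¹, k = 1.80 M⁻¹ s⁻¹)
    E → X (k = 0.0240 s⁻¹)

The clock view stands 2.3 percentage points too high in X; its ground is the flask's early stretch, with D still 96.9% at 0.200 min. At 2.0 min, E over w times X, with w at 1.72, gives feed over removal of X as 0.493, against the simulation's 0.549. The same flask read at 80 s holds E 14.7%, X 12.0% and a cZ of 36.7 mM, less than the window that gave w. With that same w as a rough value, the reckoning gives 0.712, below one: X is falling there, and it reaches 6.62% at 2.0 min.

The data stem from a simulated flask on assumed constants, and the scatter is random.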